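A small charge of free catalyst has to turn over many times to matter, so what you reckon for this flask is a slope, not a yield.

- Sunday's: left-handed substrate 0.30 M; right-handed substrate 0.30 M; gas 58 mM (held); free catalyst 4 mol%; run made earlier
- flask: left-handed substrate 0.30 M; gas 58 mM (held); free catalyst 2 mol%; right-handed substrate 0.30 M; time 3.0 min

Sunday's run (percent of the left-handed substrate and right-handed substrate together charged)

| time / s | left-handed substrate / % | right-handed substrate / % |
|---|---|---|
| 10.0 | 48.6 | 49.1 |
| 12.0 | 48.2 | 49.2 |
| 20.0 | 47.2 | 49.7 |
| 30.0 | 45.6 | 50.0 |
| 50.0 | 42.2 | 49.7 |

(scatter of a reading: 0.3 percentage points)

- free catalyst is single-handed; left-handed substrate and right-handed substrate are mirror images of each other, charged as a racemate, each of them at the stated concentration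
- at the start none of reagent is dissolved
- steps that have been proposed: free catalyst + left-handed substrate <-> catalyst intermediate A; reagent + catalyst intermediate B -> free catalyst + right-handed product; reagent + catalyst intermediate A -> free catalyst + left-handed product; gas <-> reagent; free catalyst + right-handed substrate <-> catalyst intermediate B; left-handed substrate <-> right-handed substrate
- an excess is the difference of the two amounts in percent of their sum
- an excess is below zero if the other one leads
- no earlier run changes the charge of free catalyst; that part of a forecast is a guess

* part of the left-handed substrate and right-handed substrate charged together that has reacted at 3.0 min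
* excess of left-handed product over right-handed product in the product at 3.0 min
* excess of right-handed substrate over left-handed substrate among what is left of the two at 3.0 min

1. Take the main step first. Free catalyst binds left-handed substrate as catalyst intermediate A, and reagent turns that into left-handed product, freeing the catalyst. The end state of this step is left-handed substrate consumed and right-handed substrate left over, a kinetic resolution. To see how fast it gets there, look at Sunday's run: between 30.0 s and 50.0 s the left-handed substrate falls by 3.4 percentage points, each reading carrying 0.3 points. Call the fraction of the two substrates' joint charge lost per minute at Sunday's loading, as read from these two readings, the working slope, 0.102 min⁻¹.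

2. Add the loading. No earlier run changes it, so this is a guess: the slope goes with free catalyst. This flask holds half of Sunday's loading, so over 3.0 min my conversion is 15.3%.

3. Add the mirror image. Right-handed substrate shows no fall in Sunday's run, from 49.1% to 49.7%. If it stays put in this flask, the product is close to purely left-handed, and the substrate excess is the conversion divided by the part of the joint charge not converted, which gives 18.1%.

4. Add the rest. Sunday's slope from 10.0 s to 20.0 s reads 0.0840 min⁻¹, lower than the working slope, so the slope may have been rising, though that gap lies within the scatter of the readings. I judge that such a rise and the later loss of left-handed substrate offset each other, and I keep 15.3%.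

The forecast gives 20%, 76% and 12%, on the ground that “the left-handed substrate reacts preferentially”. My conversion of 15.3% stands below its 20%, and my substrate excess of 18.1% above its 12%.

This flask gives 16.9%, 97.1% and 18.5%.

    free catalyst + left-handed substrate ⇌ catalyst intermediate A (K = 9.40 M⁻¹, k = 90.0 M⁻¹ s⁻¹)
    reagent + catalyst intermediate B → free catalyst + right-handed product (k = 0.150 M⁻¹ s⁻¹)
    reagent + catalyst intermediate A → free catalyst + left-handed product (k = 3.40 M⁻¹ s⁻¹)
    gas ⇌ reagent, rate k4*(csat - [reagent]) (kL = 0.0690 s⁻¹)
    free catalyst + right-handed substrate ⇌ catalyst intermediate B (K = 2.60 M⁻¹, k = 39.0 M⁻¹ s⁻¹)
    left-handed substrate ⇌ right-handed substrate (k = 2.00 × 10⁻⁴ s⁻¹)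

This flask's mean slope is 0.0563 min⁻¹, against 0.0510 min⁻¹ from the scaled working slope. At 3.00 min reagent in this flask is used 55 times faster through catalyst intermediate A than through catalyst intermediate B, a split that corresponds to an excess of left-handed product of 96.4% in the product forming at that moment.

In the neighbouring flask, the same as this one but with 5 mol% of free catalyst, the working slope scaled by loading gives 38.2% over 3.0 min. The computed neighbouring flask reaches 32.4%, with 19.4% left-handed substrate remaining.

The data were computed for an exercise; scatter was added.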